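# Synthesis plan for (4S,6R)-4,6-dihydroxy-6-[(2S,10Z)-2-hydroxyheptadec-10-en-1-yl]cyclohex-2-en-1-one (22)

## The problem

Target 22 is a cyclohex-2-en-1-one with a tertiary carbinol at C6, a secondary allylic carbinol at C4 and, on C6, a seventeen-carbon chain that carries a carbinol at C2' and a (Z)-alkene at C10'. The ring is numbered C1 (ketone), C2=C3, C4, C5, C6, and the chain C1', C2' outward. Three stereocentres are needed: C4 (S), C6 (R) and C2' (S). C2' and C6 are 1,3-related through C1' and can be tied into one five-membered ring, so C2' can control C6. C4 and C6 are 1,3-related through C5, but C6 can steer C4 only weakly while the six-membered ring is still forming. The chain joins the ring at a fully substituted carbon, so either the C6–C1' bond or the C6–O bond has to be made at a quaternary centre. The 4-hydroxy enone next to an α-ketol is the fragile part: base or strong acid can eliminate the C4 hydroxyl, shift the α-ketol or open the ring, so the ring should appear late and under neutral conditions. The isolated (Z)-alkene excludes catalytic hydrogenation, ozonolysis and undirected epoxidation or dihydroxylation. The enabling feature is that C3 is a vinylic carbon bonded directly to the C4 carbinol carbon. A C3 vinylmetal and a C4 aldehyde would therefore form the C3–C4 bond, the carbinol and the ring in one operation at the final oxidation level.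

## Retrosynthesis

**Si–O bonds (22 from 21).** The last operation is removal of two silyl ethers from 21. A triethylsilyl ether on the tertiary O6 and a tert-butyldimethylsilyl ether on the secondary O2' both fall to buffered fluoride. The forward step must not expose the 4-hydroxy enone to base or strong acid.

**C3–C4 (21 from 19).** The ring is opened between the vinylic C3 and the carbinol C4, which leads to the acyclic (Z)-β-iodo enone aldehyde 19. The neighbouring cuts are less attractive. C1–C6 requires acyl-anion chemistry and gives a saturated ring. C4–C5 or C5–C6 requires enolates next to a β-oxygenated carbonyl group. The C3–C4 cut alone delivers enone and carbinol together. Precursor 19 has no ring and only the two stereocentres C6 and C2'. The forward reaction must keep the Z geometry, select one face of the aldehyde and leave the α-silyloxy ketone and the chain alkene alone.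

**Functional-group adjustment (19 from 16 via 18 and 17).** No skeletal bond is cut. The aldehyde is traced to a 4-methoxybenzyl ether and the (Z)-β-iodo enone to a terminal ynone. The ether is preferred to an acetal or an alkene as aldehyde precursor because its release is oxidative and neutral and cannot touch the chain alkene. The forward sequence needs a Z-selective hydroiodination and two mild oxidations.

**C1–C2 (16 from 12 and 13 via 15).** The ynone is cut between the ketone carbon and the alkyne, giving lactone 12 and ethynylmagnesium bromide 13. The lactone is both the acyl donor and the internal protection of O2'. It is preferred to an open-chain amide because its carbonyl group is far less hindered next to the quaternary C6. The forward step must stop after one addition.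

**C6–O (12 from 9 via 11).** The tertiary carbinol is traced to the alkylidene lactone 9 by a formal hydration of the exocyclic alkene. Here C2' controls C6, because on the five-membered ring the oxygen should enter trans to the C2' substituent. An open-chain addition to a C6 ketone would offer no comparable control.

**C5=C6, C6–C1' and the lactone C–O (9 from 7 and 8; 7 from 4 and 5).** The exocyclic alkene is cut by a Horner–Wadsworth–Emmons disconnection into phosphono lactone 7 and aldehyde 8. Lactone 7 is cut into epoxide 4 and triethyl phosphonoacetate 5. Reagent 5 supplies C1 and C6, acts as the nucleophile for the epoxide and then as the olefination handle. Epoxide 4 carries only the C2' stereocentre.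

**C1'–C2' (4 from 3, 2 and 1).** The epoxide is traced to aldehyde 2 by methylene transfer, with a kinetic resolution of racemic 3 to fix C2'. The chain and its (Z)-alkene come intact from palmitoleyl alcohol 1. Half of the material is lost in the resolution, but at the first stage and on the least valuable intermediate.

## Roads not taken

**Alternative 1:** The cut is at C2–C3 and C4–C5. Triene A1 carries a butyl vinylboronate on the C2' oxygen and has C6 as the 3-position of a 2-ethoxybutadiene. On heating it would close in a type 2 intramolecular Diels–Alder reaction to the bridged boronate A2.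
- Merits: two ring bonds form in one step from a precursor with a single stereocentre. The tether fixes the regiochemistry and relays C2' to C4, and C–B oxidation would give the C4 hydroxyl with retention.
- Weak points: A2 has neither the C6 hydroxyl nor the C2=C3 alkene. The bridge lies over the ring face on which C1' must end up, so an oxidant attacking the bridgehead enol ether from the open face would place the C6 oxygen trans to the C4 substituent, opposite to 22. The tether would have to be removed first and its control would be lost.
- Further weak points: dehydrogenation at C2–C3 would then be needed on an α-ketol, which is the treatment the target tolerates least. The dienophile is unactivated, the product is a strained bridgehead alkene, and the mixed boronate is hydrolytically labile.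
- Comparison: this road is better in the way C4 is set, through a tether and not by 1,3-induction. The chosen plan answers with ligand control and an inversion as correction, and its key step leaves only a desilylation, where A2 would need at least three redox adjustments.

**Alternative 2:** No ring C–C bond is made. The ring comes from arene A3 by Birch reduction, enol ether hydrolysis and α-hydroxylation, giving the β,γ-unsaturated α-hydroxy ketone A4. The key step is epoxidation of the C3=C4 alkene of A4 with VO(acac)2 and tert-butyl hydroperoxide, directed by the C6 hydroxyl, to epoxy ketone A5. Mild base would then open A5 to the 4-hydroxy enone A6.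
- Merits: hydroxyl-directed oxygen delivery is a strong and reliable way to place the C4 oxygen cis to the C6 hydroxyl. Direction also distinguishes the ring alkene from the chain alkene, and the ring carbons are inexpensive.
- Weak points: C6 has to be set by α-hydroxylation of a ketone whose only stereocentre is the exocyclic C2'. That is open-chain 1,3-induction and is likely to give mixtures unless a chiral oxidant is used. The β,γ-unsaturated ketone can slip into conjugation at every basic or acidic step, which would move the alkene away from C3=C4 and cancel the relay.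
- Comparison: this road is stronger at C4 and weaker at C6, the mirror image of the chosen plan. The chosen plan sets C6 by a ring-based relay and never has to preserve a β,γ-enone. The step counts are similar, and this alternative would be shorter if the C6 problem were solved.

**Alternative 3:** The cut is at C1–C6. Keto aldehyde A7 would be closed by an aminoindanol-derived N-pentafluorophenyl triazolium tetrafluoroborate and Et3N in an aldehyde–ketone benzoin reaction to give the α-ketol A8.
- Merits: the tertiary carbinol and the ring form together without metals, the C4 stereocentre is in place before the ring closes and cannot be lost, and the catalyst sets C6.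
- Weak points: A8 is the 2,3-dihydro compound, so C2=C3 must be introduced afterwards by oxidation of a ketone that already bears the α-ketol. In A7 the ketone is flanked by two nearly identical CH2CH(OSi) arms, so the catalyst has little to distinguish the two faces. Both arms are β-silyloxy ketones and can eliminate under the basic conditions. The enolizable aldehyde and ketone can also undergo intramolecular aldol reactions to five-membered rings. A7 needs two separately set carbinols in a 1,5-relationship.
- Comparison: this road is better in that C4 is secure. The chosen plan answers with a key step that gives the enone directly and with C6 control from C2' through a lactone instead of through catalyst discrimination of two similar arms.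

Key step: step 13

Remark: the ring locants C1 (ketone) to C6 (tertiary carbinol) and the chain locants C1', C2' of the target are used for the corresponding atoms of all intermediates.

Remark: palmitoleyl alcohol 1, the commercial reduced form of palmitoleic acid, is taken as the source of the chain.

Assumption: of the two antipodes of the oxazoline sulfonamide ligand in step 13, the one that favours the 4S carbinol is identified by a preliminary comparison, and the route is written for that antipode.

## Route

Step 1
Reactants: 1 (9Z)-hexadec-9-en-1-ol (palmitoleyl alcohol)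
Product: 2 (9Z)-hexadec-9-enal
Conditions: TEMPO (2,2,6,6-tetramethylpiperidin-1-oxyl, cat.), PhI(OAc)2, CH2Cl2, rt
Reagents that add atoms: none
Why: Oxoammonium (TEMPO) oxidation of a primary alcohol stops at the aldehyde and neither oxidizes nor isomerizes the isolated (Z)-alkene.

Step 2
Reactants: 2 (9Z)-hexadec-9-enal
Product: 3 rac-2-[(8Z)-pentadec-8-en-1-yl]oxirane
Conditions: Me3S+ I−, n-BuLi, THF, −10 °C to rt
Reagents that add atoms: trimethylsulfonium iodide, C[S+](C)C.[I-]
Why: Corey–Chaykovsky methylene transfer from dimethylsulfonium methylide to an aliphatic aldehyde gives the terminal epoxide; the new centre is racemic and is resolved in step 3.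

Step 3
Reactants: 3 rac-2-[(8Z)-pentadec-8-en-1-yl]oxirane
Product: 4 (2S)-2-[(8Z)-pentadec-8-en-1-yl]oxirane
Conditions: (S,S)-(salen)Co(OAc) (salen = N,N'-bis(3,5-di-tert-butylsalicylidene)-1,2-cyclohexanediamine dianion; 0.5 mol %), H2O (0.55 equiv), THF, 0 °C to rt
Reagents that add atoms: none
Why: Hydrolytic kinetic resolution: the trivalent cobalt salen acetate of (S,S) configuration is taken as the antipode that hydrolyses the (R)-enantiomer of 1-alkyl oxiranes, so the (S)-epoxide should be recovered and fixes C2'; the diol is removed by chromatography.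

Step 4
Reactants: 4 (2S)-2-[(8Z)-pentadec-8-en-1-yl]oxirane; 5 triethyl phosphonoacetate
Product: 7 diethyl [(5S)-2-oxo-5-[(8Z)-pentadec-8-en-1-yl]oxolan-3-yl]phosphonate (C3 epimers), via hydroxy phosphonoester 6 (not isolated)
Conditions: NaOEt, EtOH, 78 °C; aq. HCl work-up
Reagents that add atoms: none
Why: Epoxide opening by a stabilized carbanion followed by lactonization: the sodium salt of 5 attacks the unsubstituted epoxide carbon (SN2) and the C2' alkoxide of 6 closes onto the ethyl ester; the C2'–O bond is untouched, so C2' is retained.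

Step 5
Reactants: 7 diethyl [(5S)-2-oxo-5-[(8Z)-pentadec-8-en-1-yl]oxolan-3-yl]phosphonate; 8 (4-methoxybenzyloxy)acetaldehyde
Product: 9 (5S)-3-[2-(4-methoxybenzyloxy)ethylidene]-5-[(8Z)-pentadec-8-en-1-yl]oxolan-2-one (E/Z mixture at the exocyclic alkene)
Conditions: NaH, THF, 0 °C; then 8, 0 °C to rt
Reagents that add atoms: none
Why: Horner–Wadsworth–Emmons olefination of an α-phosphono lactone with the anion formed before the base-sensitive aldehyde is added; the alkene geometry does not matter because the alkene is consumed in step 6.

Step 6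
Reactants: 9 (5S)-3-[2-(4-methoxybenzyloxy)ethylidene]-5-[(8Z)-pentadec-8-en-1-yl]oxolan-2-one
Product: 11 (3S,5S)-3-hydroxy-3-[2-(4-methoxybenzyloxy)ethyl]-5-[(8Z)-pentadec-8-en-1-yl]oxolan-2-one, via hydroperoxy lactone 10 (not isolated)
Conditions: Mn(dpm)3 (dpm = 2,2,6,6-tetramethylheptane-3,5-dionate; cat.), PhSiH3, O2 (1 atm), i-PrOH/CH2Cl2, 0 °C; then P(OEt)3
Reagents that add atoms: dioxygen, O=O
Why: Mukaiyama hydration: a manganese hydride transfers H to the exocyclic C5, the tertiary α-acyl radical at C6 captures O2 and the phosphite reduces hydroperoxide 10. The oxygen should enter the ring face trans to the C2' substituent, which gives the 3S carbinol (C6 of the target); the unactivated 1,2-disubstituted chain alkene is a poor hydrogen-atom acceptor and should remain.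

Step 7
Reactants: 11 (3S,5S)-3-hydroxy-3-[2-(4-methoxybenzyloxy)ethyl]-5-[(8Z)-pentadec-8-en-1-yl]oxolan-2-one
Product: 12 (3S,5S)-3-[2-(4-methoxybenzyloxy)ethyl]-5-[(8Z)-pentadec-8-en-1-yl]-3-(triethylsilyloxy)oxolan-2-one
Conditions: Et3SiOTf, 2,6-lutidine, CH2Cl2, −78 to 0 °C
Reagents that add atoms: triethylsilyl trifluoromethanesulfonate, CC[Si](CC)(CC)OS(=O)(=O)C(F)(F)F
Why: Silyl triflate silylation of a tertiary α-hydroxy lactone; O6 must be capped before the ynone is made, because a free α'-hydroxy ynone would close to a 3(2H)-furanone.

Step 8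
Reactants: 12 (3S,5S)-3-[2-(4-methoxybenzyloxy)ethyl]-5-[(8Z)-pentadec-8-en-1-yl]-3-(triethylsilyloxy)oxolan-2-one; 13 ethynylmagnesium bromide
Product: 15 (4S,6S,14Z)-6-hydroxy-4-[2-(4-methoxybenzyloxy)ethyl]-4-(triethylsilyloxy)henicos-14-en-1-yn-3-one, via bromomagnesium lactolate 14 (not isolated)
Conditions: HC≡CMgBr (3 equiv), THF, −78 to 0 °C; sat. aq. NH4Cl
Reagents that add atoms: none
Why: Addition of an alkynyl Grignard reagent to a lactone; adduct 14 should persist as the cyclic magnesium lactolate until the quench, which guards against a second addition, and the quench releases the γ-hydroxy ynone (in equilibrium with its cyclic hemiketal form), which is carried on without delay.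

Step 9
Reactants: 15 (4S,6S,14Z)-6-hydroxy-4-[2-(4-methoxybenzyloxy)ethyl]-4-(triethylsilyloxy)henicos-14-en-1-yn-3-one
Product: 16 (4S,6S,14Z)-6-(tert-butyldimethylsilyloxy)-4-[2-(4-methoxybenzyloxy)ethyl]-4-(triethylsilyloxy)henicos-14-en-1-yn-3-one
Conditions: t-BuMe2SiOTf, 2,6-lutidine, CH2Cl2, −78 °C
Reagents that add atoms: tert-butyldimethylsilyl trifluoromethanesulfonate, CC(C)(C)[Si](C)(C)OS(=O)(=O)C(F)(F)F
Why: Silylation of the open-chain secondary alcohol removes it from the ring–chain equilibrium; a hindered, non-nucleophilic base is used because imidazole or amines would add to the terminal ynone.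

Step 10
Reactants: 16 (4S,6S,14Z)-6-(tert-butyldimethylsilyloxy)-4-[2-(4-methoxybenzyloxy)ethyl]-4-(triethylsilyloxy)henicos-14-en-1-yn-3-one
Product: 17 (1Z,4S,6S,14Z)-6-(tert-butyldimethylsilyloxy)-1-iodo-4-[2-(4-methoxybenzyloxy)ethyl]-4-(triethylsilyloxy)henicosa-1,14-dien-3-one
Conditions: NaI, AcOH (3 equiv), MeCN, 0 °C to rt, dark
Reagents that add atoms: sodium iodide, [Na+].[I-]
Why: Hydroiodination of a terminal ynone: conjugate addition of iodide and protonation of the allenolate anti to iodine should give the (Z)-β-iodo enone under kinetic control; a few equivalents of AcOH in MeCN for a short time should spare both silyl ethers.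

Step 11
Reactants: 17 (1Z,4S,6S,14Z)-6-(tert-butyldimethylsilyloxy)-1-iodo-4-[2-(4-methoxybenzyloxy)ethyl]-4-(triethylsilyloxy)henicosa-1,14-dien-3-one
Product: 18 (1Z,4S,6S,14Z)-6-(tert-butyldimethylsilyloxy)-4-(2-hydroxyethyl)-1-iodo-4-(triethylsilyloxy)henicosa-1,14-dien-3-one
Conditions: DDQ, CH2Cl2/pH 7 buffer, 0 °C, dark
Reagents that add atoms: none
Why: Oxidative cleavage of a 4-methoxybenzyl ether by DDQ; under buffered conditions the silyl ethers, the vinyl iodide and the isolated alkene are not attacked.

Step 12
Reactants: 18 (1Z,4S,6S,14Z)-6-(tert-butyldimethylsilyloxy)-4-(2-hydroxyethyl)-1-iodo-4-(triethylsilyloxy)henicosa-1,14-dien-3-one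
Product: 19 (3R,5S,13Z)-5-(tert-butyldimethylsilyloxy)-3-[(2Z)-3-iodoprop-2-enoyl]-3-(triethylsilyloxy)icos-13-enal
Conditions: Dess–Martin periodinane, NaHCO3, CH2Cl2, 0 °C to rt
Reagents that add atoms: none
Why: Dess–Martin oxidation of a primary alcohol under buffered, non-basic conditions, which avoids β-elimination of the C6 silyloxy group from the new aldehyde; 19 is used at once.

Step 13
Reactants: 19 (3R,5S,13Z)-5-(tert-butyldimethylsilyloxy)-3-[(2Z)-3-iodoprop-2-enoyl]-3-(triethylsilyloxy)icos-13-enal
Product: 21 (4S,6S)-6-[(2S,10Z)-2-(tert-butyldimethylsilyloxy)heptadec-10-en-1-yl]-4-hydroxy-6-(triethylsilyloxy)cyclohex-2-en-1-one, via vinylchromium dichloride 20 (not isolated)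
Conditions: CrCl2 (6 equiv), N-[2-(4-isopropyl-4,5-dihydrooxazol-2-yl)-6-methylphenyl]methanesulfonamide (chiral oxazoline sulfonamide ligand, 6.6 equiv), Et3N, NiCl2 (cat.), THF, rt, 0.01 M; aq. work-up
Reagents that add atoms: none
Why: Zerovalent nickel, formed from NiCl2 by CrCl2, inserts into the C3–I bond with retention of the Z geometry, and transmetallation to trivalent chromium gives vinylchromium 20, which adds to the C4 aldehyde through a four-centre transition state (Nozaki–Hiyama–Kishi reaction). The closest known reaction type is the intramolecular Nozaki–Hiyama–Kishi cyclization of (Z)-β-iodo enones and enoates onto aldehydes. The ring closes in the 6-exo-trig mode, with C3 attacking the carbonyl carbon C4 and the C=O bond outside the new ring; only the Z iodide can close, because it holds the C3–Cr bond cis to C1. The new C4 stereocentre is set by the aldehyde face that is attacked; the 1,3-bias from the quaternary C6 is expected to be weak, so the chiral sulfonamide on chromium is relied on to direct attack to the face that places the C4 oxygen cis to the C6 silyloxy group (4S). The step needs chemoselectivity for the C–I bond over the enone, the α-silyloxy ketone, the β-silyloxy aldehyde and the chain alkene; the neutral divalent chromium medium should secure it, because no enolate is formed and vinylchromium reagents add to aldehydes far faster than to ketones. The 4-hydroxy enone is released from its chromium alkoxide only on aqueous work-up and is never exposed to base.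

Step 14
Reactants: 21 (4S,6S)-6-[(2S,10Z)-2-(tert-butyldimethylsilyloxy)heptadec-10-en-1-yl]-4-hydroxy-6-(triethylsilyloxy)cyclohex-2-en-1-one
Product: 22 (4S,6R)-4,6-dihydroxy-6-[(2S,10Z)-2-hydroxyheptadec-10-en-1-yl]cyclohex-2-en-1-one
Conditions: HF·pyridine, pyridine, THF, 0 °C to rt
Reagents that add atoms: none
Why: Fluoride-mediated cleavage of the tertiary triethylsilyl and the secondary tert-butyldimethylsilyl ether in a pyridine-buffered medium, which should leave the 4-hydroxy enone and the α-ketol intact; no stereocentre is touched.

## Compound list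

1 | (9Z)-hexadec-9-en-1-ol (palmitoleyl alcohol) | CCCCCC/C=C\CCCCCCCCO | starting material
2 | (9Z)-hexadec-9-enal | CCCCCC/C=C\CCCCCCCC=O | intermediate
3 | rac-2-[(8Z)-pentadec-8-en-1-yl]oxirane | CCCCCC/C=C\CCCCCCCC1CO1 | intermediate
4 | (2S)-2-[(8Z)-pentadec-8-en-1-yl]oxirane | CCCCCC/C=C\CCCCCCC[C@H]1CO1 | intermediate
5 | triethyl phosphonoacetate | CCOC(=O)CP(=O)(OCC)OCC | starting material
6 | ethyl (4S,12Z)-2-(diethoxyphosphoryl)-4-hydroxynonadec-12-enoate (C2 epimers) | CCCCCC/C=C\CCCCCCC[C@H](O)CC(C(=O)OCC)P(=O)(OCC)OCC | intermediate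
7 | diethyl [(5S)-2-oxo-5-[(8Z)-pentadec-8-en-1-yl]oxolan-3-yl]phosphonate (C3 epimers) | CCCCCC/C=C\CCCCCCC[C@H]1CC(C(=O)O1)P(=O)(OCC)OCC | intermediate
8 | (4-methoxybenzyloxy)acetaldehyde | COc1ccc(COCC=O)cc1 | starting material
9 | (5S)-3-[2-(4-methoxybenzyloxy)ethylidene]-5-[(8Z)-pentadec-8-en-1-yl]oxolan-2-one (E/Z mixture) | CCCCCC/C=C\CCCCCCC[C@H]1CC(=CCOCc2ccc(OC)cc2)C(=O)O1 | intermediate
10 | (3S,5S)-3-hydroperoxy-3-[2-(4-methoxybenzyloxy)ethyl]-5-[(8Z)-pentadec-8-en-1-yl]oxolan-2-one | CCCCCC/C=C\CCCCCCC[C@H]1C[C@@](OO)(CCOCc2ccc(OC)cc2)C(=O)O1 | intermediate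
11 | (3S,5S)-3-hydroxy-3-[2-(4-methoxybenzyloxy)ethyl]-5-[(8Z)-pentadec-8-en-1-yl]oxolan-2-one | CCCCCC/C=C\CCCCCCC[C@H]1C[C@@](O)(CCOCc2ccc(OC)cc2)C(=O)O1 | intermediate
12 | (3S,5S)-3-[2-(4-methoxybenzyloxy)ethyl]-5-[(8Z)-pentadec-8-en-1-yl]-3-(triethylsilyloxy)oxolan-2-one | CCCCCC/C=C\CCCCCCC[C@H]1C[C@@](O[Si](CC)(CC)CC)(CCOCc2ccc(OC)cc2)C(=O)O1 | intermediate
13 | ethynylmagnesium bromide | C#C[Mg]Br | starting material
14 | bromomagnesium (3S,5S)-2-ethynyl-3-[2-(4-methoxybenzyloxy)ethyl]-5-[(8Z)-pentadec-8-en-1-yl]-3-(triethylsilyloxy)oxolan-2-olate (C2 epimers) | CCCCCC/C=C\CCCCCCC[C@H]1C[C@@](O[Si](CC)(CC)CC)(CCOCc2ccc(OC)cc2)C(O[Mg]Br)(C#C)O1 | intermediate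
15 | (4S,6S,14Z)-6-hydroxy-4-[2-(4-methoxybenzyloxy)ethyl]-4-(triethylsilyloxy)henicos-14-en-1-yn-3-one | CCCCCC/C=C\CCCCCCC[C@H](O)C[C@@](O[Si](CC)(CC)CC)(CCOCc1ccc(OC)cc1)C(=O)C#C | intermediate
16 | (4S,6S,14Z)-6-(tert-butyldimethylsilyloxy)-4-[2-(4-methoxybenzyloxy)ethyl]-4-(triethylsilyloxy)henicos-14-en-1-yn-3-one | CCCCCC/C=C\CCCCCCC[C@H](O[Si](C)(C)C(C)(C)C)C[C@@](O[Si](CC)(CC)CC)(CCOCc1ccc(OC)cc1)C(=O)C#C | intermediate
17 | (1Z,4S,6S,14Z)-6-(tert-butyldimethylsilyloxy)-1-iodo-4-[2-(4-methoxybenzyloxy)ethyl]-4-(triethylsilyloxy)henicosa-1,14-dien-3-one | CCCCCC/C=C\CCCCCCC[C@H](O[Si](C)(C)C(C)(C)C)C[C@@](O[Si](CC)(CC)CC)(CCOCc1ccc(OC)cc1)C(=O)/C=C\I | intermediate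
18 | (1Z,4S,6S,14Z)-6-(tert-butyldimethylsilyloxy)-4-(2-hydroxyethyl)-1-iodo-4-(triethylsilyloxy)henicosa-1,14-dien-3-one | CCCCCC/C=C\CCCCCCC[C@H](O[Si](C)(C)C(C)(C)C)C[C@@](O[Si](CC)(CC)CC)(CCO)C(=O)/C=C\I | intermediate
19 | (3R,5S,13Z)-5-(tert-butyldimethylsilyloxy)-3-[(2Z)-3-iodoprop-2-enoyl]-3-(triethylsilyloxy)icos-13-enal | CCCCCC/C=C\CCCCCCC[C@H](O[Si](C)(C)C(C)(C)C)C[C@@](O[Si](CC)(CC)CC)(CC=O)C(=O)/C=C\I | intermediate
20 | (3R,5S,13Z)-5-(tert-butyldimethylsilyloxy)-3-[(2Z)-3-(dichlorochromio)prop-2-enoyl]-3-(triethylsilyloxy)icos-13-enal (C3 vinylchromium dichloride, trivalent chromium) | CCCCCC/C=C\CCCCCCC[C@H](O[Si](C)(C)C(C)(C)C)C[C@@](O[Si](CC)(CC)CC)(CC=O)C(=O)/C=C\[Cr](Cl)Cl | intermediate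
21 | (4S,6S)-6-[(2S,10Z)-2-(tert-butyldimethylsilyloxy)heptadec-10-en-1-yl]-4-hydroxy-6-(triethylsilyloxy)cyclohex-2-en-1-one | CCCCCC/C=C\CCCCCCC[C@H](O[Si](C)(C)C(C)(C)C)C[C@@]1(O[Si](CC)(CC)CC)C[C@H](O)C=CC1=O | intermediate
22 | (4S,6R)-4,6-dihydroxy-6-[(2S,10Z)-2-hydroxyheptadec-10-en-1-yl]cyclohex-2-en-1-one | CCCCCC/C=C\CCCCCCC[C@H](O)C[C@@]1(O)C[C@H](O)C=CC1=O | target

## Step count and least certain steps

Total step count: 14. Longest linear sequence: 14 steps (1 to 22); 5, 8 and 13 enter as purchased reagents.

**Step 13 (key step).** The most likely failure is unselective or reversed attack on the two faces of the C4 aldehyde. The substrate bias from C6 is weak, and a pseudo-equatorial preference of the chain at C6 may even favour the trans arrangement of the two ring oxygens. Isomerization of the iodide to the E form before insertion, or protonation of the vinylchromium, would lower conversion.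

Fallback: starting from 19, the closure is run with CrCl2 and catalytic NiCl2 alone in DMSO, and the substrate-controlled product, the C4 epimer F1, is accepted. F1 is inverted under Mitsunobu conditions (4-nitrobenzoic acid, PPh3, diisopropyl azodicarboxylate, THF) to the 4-nitrobenzoate of 21, F2. SN2 displacement at C4 is expected because the SN2' position is α to the ketone. Methanolysis of F2 (K2CO3, MeOH, 0 °C) returns to the route at 21; C6 is quaternary, so the brief base treatment cannot aromatize the ring.

**Step 6.** The most likely failure is insufficient face selection when the planar C6 radical captures oxygen, because the controlling substituent is two ring atoms away and the transition state is early. Simple reduction to the saturated lactone can also compete.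

Fallback: starting from 9, conjugate reduction with [(Ph3P)CuH]6 (cat.) and PhSiH3 gives the saturated lactone F3. Its potassium enolate (KN(SiMe3)2, THF, −78 °C) is hydroxylated with 2-(phenylsulfonyl)-3-phenyloxaziridine. The bulky electrophile should approach the enolate face anti to the C2' substituent, and the sequence returns to the route at 11.

**Step 8.** The most likely failures are collapse of the lactolate before the quench followed by a second addition, migration of the triethylsilyl group from O6 to the neighbouring alkoxide, or sluggish addition of the mild Grignard nucleophile to the hindered lactone.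

Fallback: starting from 12, the lactone is opened with Me2AlN(OMe)Me (from AlMe3 and N,O-dimethylhydroxylamine hydrochloride, CH2Cl2) to the hydroxy Weinreb amide F4. The C2' hydroxyl is silylated (t-BuMe2SiOTf, 2,6-lutidine) to the silyl ether F5. Reagent 13 is then added to the amide, whose chelated adduct cannot react twice, and the sequence returns to the route at 16.

**Step 10 (with steps 11 and 12).** The most likely failure is isomerization of the (Z)-β-iodo enone to the E isomer under acid, light or the two operations that follow; the E isomer cannot cyclize. Partial loss of the triethylsilyl ether in AcOH is a lesser concern.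

Fallback: the order of events is changed so that the iodide is made last. Starting from 16, DDQ gives the ynone alcohol F6 and Dess–Martin oxidation gives the ynone aldehyde F7. Hydroiodination of F7 with NaI and AcOH then returns to the route at 19, which goes directly into step 13.

## Further compounds

F1 | step 13 | (4R,6S)-6-[(2S,10Z)-2-(tert-butyldimethylsilyloxy)heptadec-10-en-1-yl]-4-hydroxy-6-(triethylsilyloxy)cyclohex-2-en-1-one (C4 epimer of 21) | CCCCCC/C=C\CCCCCCC[C@H](O[Si](C)(C)C(C)(C)C)C[C@@]1(O[Si](CC)(CC)CC)C[C@@H](O)C=CC1=O
F2 | step 13 | 4-nitrobenzoate ester of 21 at O4 | CCCCCC/C=C\CCCCCCC[C@H](O[Si](C)(C)C(C)(C)C)C[C@@]1(O[Si](CC)(CC)CC)C[C@H](OC(=O)c2ccc(cc2)[N+](=O)[O-])C=CC1=O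
F3 | step 6 | (5S)-3-[2-(4-methoxybenzyloxy)ethyl]-5-[(8Z)-pentadec-8-en-1-yl]oxolan-2-one (C3 epimers) | CCCCCC/C=C\CCCCCCC[C@H]1CC(CCOCc2ccc(OC)cc2)C(=O)O1
F4 | step 8 | (2S,4S,12Z)-4-hydroxy-N-methoxy-2-[2-(4-methoxybenzyloxy)ethyl]-N-methyl-2-(triethylsilyloxy)nonadec-12-enamide | CCCCCC/C=C\CCCCCCC[C@H](O)C[C@@](O[Si](CC)(CC)CC)(CCOCc1ccc(OC)cc1)C(=O)N(C)OC
F5 | step 8 | (2S,4S,12Z)-4-(tert-butyldimethylsilyloxy)-N-methoxy-2-[2-(4-methoxybenzyloxy)ethyl]-N-methyl-2-(triethylsilyloxy)nonadec-12-enamide | CCCCCC/C=C\CCCCCCC[C@H](O[Si](C)(C)C(C)(C)C)C[C@@](O[Si](CC)(CC)CC)(CCOCc1ccc(OC)cc1)C(=O)N(C)OC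
F6 | step 10 | (4S,6S,14Z)-6-(tert-butyldimethylsilyloxy)-4-(2-hydroxyethyl)-4-(triethylsilyloxy)henicos-14-en-1-yn-3-one | CCCCCC/C=C\CCCCCCC[C@H](O[Si](C)(C)C(C)(C)C)C[C@@](O[Si](CC)(CC)CC)(CCO)C(=O)C#C
F7 | step 10 | (3R,5S,13Z)-5-(tert-butyldimethylsilyloxy)-3-(prop-2-ynoyl)-3-(triethylsilyloxy)icos-13-enal | CCCCCC/C=C\CCCCCCC[C@H](O[Si](C)(C)C(C)(C)C)C[C@@](O[Si](CC)(CC)CC)(CC=O)C(=O)C#C
A1 | alternative 1 | butyl (5S,13Z)-2-ethoxy-3-methylideneicosa-1,13-dien-5-yl ethenylboronate (boronate-tethered triene) | CCCCCC/C=C\CCCCCCC[C@H](OB(OCCCC)C=C)CC(=C)C(=C)OCC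
A2 | alternative 1 | bridged bicyclic boronate with C1=C6 bridgehead enol ether and boron on C4 | CCCCCC/C=C\CCCCCCC[C@H]1CC2=C(OCC)CC[C@H](C2)B(OCCCC)O1
A3 | alternative 2 | tert-butyl{[(2S,10Z)-1-(2-methoxyphenyl)heptadec-10-en-2-yl]oxy}dimethylsilane | CCCCCC/C=C\CCCCCCC[C@H](O[Si](C)(C)C(C)(C)C)Cc1ccccc1OC
A4 | alternative 2 | (6S)-6-[(2S,10Z)-2-(tert-butyldimethylsilyloxy)heptadec-10-en-1-yl]-6-hydroxycyclohex-3-en-1-one | CCCCCC/C=C\CCCCCCC[C@H](O[Si](C)(C)C(C)(C)C)C[C@@]1(O)CC=CCC1=O
A5 | alternative 2 | 3,4-epoxy ketone with the oxirane cis to the C6 hydroxyl | CCCCCC/C=C\CCCCCCC[C@H](O[Si](C)(C)C(C)(C)C)C[C@@]1(O)C[C@@H]2O[C@@H]2CC1=O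
A6 | alternative 2 | 2'-O-tert-butyldimethylsilyl ether of 22 | CCCCCC/C=C\CCCCCCC[C@H](O[Si](C)(C)C(C)(C)C)C[C@@]1(O)C[C@H](O)C=CC1=O
A7 | alternative 3 | (4R,8S,16Z)-4,8-bis(tert-butyldimethylsilyloxy)-6-oxotricos-16-enal | CCCCCC/C=C\CCCCCCC[C@H](O[Si](C)(C)C(C)(C)C)CC(=O)C[C@H](O[Si](C)(C)C(C)(C)C)CCC=O
A8 | alternative 3 | 2,3-dihydro-22 as its 4-O,2'-O-bis(tert-butyldimethylsilyl) ether | CCCCCC/C=C\CCCCCCC[C@H](O[Si](C)(C)C(C)(C)C)C[C@@]1(O)C[C@H](O[Si](C)(C)C(C)(C)C)CCC1=O
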